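**Retrosynthetic overview**
1. Feature used: in this eudesmane the quaternary C10 (bearing C14) is β to the C6 oxygen, and the C4 tertiary carbinol is β to C6 through C5. A ring-B C6 enone can therefore accept methyl at C10 and close C4–C5 (ring A) from its C5 enolate.
2. Key disconnections: C10–C14 (conjugate methylation) and C4–C5 (aldol onto the C4 methyl ketone of the C10 side chain), both in one operation on enone 12; afterwards C7–C11 (aldol with methyl pyruvate) and C6=O to 6α-OH.
3. Ring order: ring B first, from cis,cis-cyclohexane-1,3,5-triol (its carbinol carbons become C6, C8 and C10; enzymatic desymmetrization fixes C8). The C1–C4/C15 arm is built on C10 by vinyl addition, oxidative transposition, cleavage to the C1 aldehyde, catalytic asymmetric butenylzinc addition (sets C1) and Wacker oxidation. Ring A is closed second, in the key step.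
4. End game: C6 is reduced under thermodynamic control before the 11(13) double bond exists; the O8 triethylsilyl group is exchanged for acetyl; fluoride desilylation.

Key step: step 10

Remark 1: eudesmane numbering is used from compound 10 on (ring A: C1–C5 and C10; ring B: C5–C10). The side chain of 12 is 4-oxopentyl (C1–C4 and C15); a chain one carbon longer would close a seven-membered ring.
Remark 2 (assumption): the lipase is taken to acetylate the hydroxyl shown acetylated in 3; if its sense is opposite, hydrolysis of the meso-diacetate with the same lipase gives 3.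
Remark 3 (assumption): (+)-MIB is taken to give the (R)-carbinol from this alkenyl aldehyde, by analogy with its sense for aryl and alkenyl aldehydes; the antipodal ligand is used otherwise.

Step 1
Reactants: 1 cis,cis-cyclohexane-1,3,5-triol
Product: 2 (1R,3S,5s)-5-(triethylsilyloxy)cyclohexane-1,3-diol (meso)
Conditions: TESCl (1.0 equiv), imidazole, DMF, 0 °C
Reagents that add atoms: chlorotriethylsilane, CC[Si](Cl)(CC)CC
Why: Statistical monosilylation (silyl ether formation) of a triol with three equivalent hydroxyls should give the meso mono-ether as the main product and creates no stereocenter.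

Step 2
Reactants: 2 (1R,3S,5s)-5-(triethylsilyloxy)cyclohexane-1,3-diol
Product: 3 (1R,3S,5S)-3-hydroxy-5-(triethylsilyloxy)cyclohexyl acetate
Conditions: vinyl acetate, Amano lipase PS, t-BuOMe, rt
Reagents that add atoms: vinyl acetate, CC(=O)OC=C
Why: Lipase-catalysed irreversible transesterification (enzymatic desymmetrization of a meso-diol) acetylates one of the two enantiotopic hydroxyls, which fixes the absolute configuration of the carbon that becomes C8.

Step 3
Reactants: 3 (1R,3S,5S)-3-hydroxy-5-(triethylsilyloxy)cyclohexyl acetate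
Product: 5 (5R)-5-(triethylsilyloxy)cyclohex-2-en-1-one, via (1S,5R)-3-oxo-5-(triethylsilyloxy)cyclohexyl acetate 4 (not isolated)
Conditions: Dess–Martin periodinane, NaHCO3, CH2Cl2, 0 °C → rt; then DBU, 0 °C
Reagents that add atoms: none
Why: Dess–Martin oxidation gives the β-acetoxy ketone, which loses acetic acid by E1cB elimination under DBU while the poorer silanolate leaving group stays, so the stereocenter is untouched.

Step 4
Reactants: 5 (5R)-5-(triethylsilyloxy)cyclohex-2-en-1-one
Product: 6 (5R)-1-ethenyl-5-(triethylsilyloxy)cyclohex-2-en-1-ol (both C1 epimers)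
Conditions: CH2=CHMgBr, CeCl3, THF, −78 °C; aq. NH4Cl
Reagents that add atoms: vinylmagnesium bromide, C=C[Mg]Br
Why: CeCl3-mediated 1,2-addition of the vinyl Grignard reagent to the enone carbonyl (the carbon that becomes C10) suppresses conjugate addition and enolization, and the new carbinol center is irrelevant because it becomes sp2 in the next step.

Step 5
Reactants: 6 (5R)-1-ethenyl-5-(triethylsilyloxy)cyclohex-2-en-1-ol
Product: 7 (5S)-3-ethenyl-5-(triethylsilyloxy)cyclohex-2-en-1-one
Conditions: (C5H5NH)2Cr2O7, 4 Å molecular sieves, CH2Cl2, rt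
Reagents that add atoms: pyridinium dichromate (the carbonyl oxygen passes through the chromate ester), c1cc[nH+]cc1.c1cc[nH+]cc1.[O-][Cr](=O)(=O)O[Cr](=O)(=O)[O-]
Why: Babler–Dauben oxidative 1,3-transposition: the chromate ester of the tertiary bis-allylic alcohol should shift [3,3] into the ring and be oxidized at the secondary position, giving the linearly conjugated dienone in which the former carbonyl carbon is C10 and the new carbonyl is C6.

Step 6
Reactants: 7 (5S)-3-ethenyl-5-(triethylsilyloxy)cyclohex-2-en-1-one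
Product: 8 (5S)-3-oxo-5-(triethylsilyloxy)cyclohex-1-ene-1-carbaldehyde
Conditions: OsO4 (2 mol%), NaIO4, 2,6-lutidine, 1,4-dioxane/H2O, rt
Reagents that add atoms: sodium periodate (oxygen delivered through OsO4), [Na+].[O-]I(=O)(=O)=O
Why: Lemieux–Johnson oxidative cleavage should take the terminal, less electron-poor vinyl double bond of the dienone in preference to the trisubstituted ring enone, leaving C1 as an aldehyde.

Step 7
Reactants: 8 (5S)-3-oxo-5-(triethylsilyloxy)cyclohex-1-ene-1-carbaldehyde; 9 but-3-enylmagnesium bromide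
Product: 10 (5S)-3-[(1R)-1-hydroxypent-4-en-1-yl]-5-(triethylsilyloxy)cyclohex-2-en-1-one
Conditions: (CH2=CHCH2CH2)2Zn [from 9 and ZnCl2 in Et2O; magnesium salts precipitated with 1,4-dioxane and filtered off], (+)-MIB (5 mol%), toluene, 0 °C; aq. NH4Cl
Reagents that add atoms: none
Why: Amino-alcohol-catalysed enantioselective addition of a dialkylzinc to an aldehyde: the (+)-MIB–zinc complex delivers the butenyl group (C2–C4 and C15) to one face of the conjugated aldehyde and sets C1 as R under catalyst control, while the enone is inert to uncatalysed dialkylzinc.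

Step 8
Reactants: 10 (5S)-3-[(1R)-1-hydroxypent-4-en-1-yl]-5-(triethylsilyloxy)cyclohex-2-en-1-one
Product: 11 (5S)-3-[(1R)-1-(tert-butyldimethylsilyloxy)pent-4-en-1-yl]-5-(triethylsilyloxy)cyclohex-2-en-1-one
Conditions: TBSCl, imidazole, DMAP (cat.), DMF, rt
Reagents that add atoms: tert-butylchlorodimethylsilane, CC(C)(C)[Si](C)(C)Cl
Why: Silyl ether formation at the only free hydroxyl; a silyl ether is chosen for O1 because, as a γ-substituent of the enone, it should resist reductive cleavage by the cuprate.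

Step 9
Reactants: 11 (5S)-3-[(1R)-1-(tert-butyldimethylsilyloxy)pent-4-en-1-yl]-5-(triethylsilyloxy)cyclohex-2-en-1-one
Product: 12 (5S)-3-[(1R)-1-(tert-butyldimethylsilyloxy)-4-oxopentyl]-5-(triethylsilyloxy)cyclohex-2-en-1-one
Conditions: PdCl2 (10 mol%), Cu(OAc)2 (20 mol%), O2 (1 atm), DMA/H2O, rt
Reagents that add atoms: water, O
Why: Tsuji–Wacker oxidation should convert the terminal alkene into the methyl ketone (C4 and C15) with Markovnikov selectivity, leave the electron-poor enone double bond alone, and, with the acetate-buffered copper co-oxidant, stay mild enough for the triethylsilyl ether.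

Step 10
Reactants: 12 (5S)-3-[(1R)-1-(tert-butyldimethylsilyloxy)-4-oxopentyl]-5-(triethylsilyloxy)cyclohex-2-en-1-one
Product: 15 1β-(tert-butyldimethylsilyloxy)-4α-hydroxy-8α-(triethylsilyloxy)-11,12,13-trinor-5α-eudesman-6-one, via C5 lithium enolate 13 (not isolated), via cis-fused 5β lithium aldolate 14 (not isolated)
Conditions: Me2CuLi (3 equiv, from MeLi and CuI), Et2O, −40 °C, then 0 °C → rt; aq. NH4Cl/NH3
Reagents that add atoms: lithium dimethylcuprate (made in the flask from methyllithium, [Li]C, and CuI), [Li+].C[Cu-]C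
Why: Me2CuLi (monovalent copper) adds methyl to C10 of the 3,5-disubstituted cyclohexenone along the axial trajectory on the face anti to the pseudo-equatorial C8 triethylsilyloxy group, which forms C10–C14 with the methyl β and leaves the regiodefined C5 lithium enolate 13, the γ-silyl ether at C1 being too poor a leaving group for reductive loss. The closest known reaction type is the tandem cuprate conjugate addition–intramolecular aldol cyclization of 3-(oxoalkyl)cycloalk-2-enones. Ring A closes by a 6-(enolexo)-exo-trig aldol addition of C5 to the C4 methyl ketone (C4–C5), with lithium bridging O4 and O6. The C1–C4 arm reaches C5 first on the α face and gives the cis-fused aldolate 14, but a ketone–ketone lithium aldolate reverts above about −20 °C, so holding the mixture at 0 °C to room temperature should let C5 and C4 equilibrate through the reopened C5 enolate. The expected sink is the trans-fused 5α-H aldolate, the only isomer in which C6=O eclipses the C5–C4 bond so that O6 and an equatorial O4 on the open α face next to H5 hold lithium in a flat six-membered chelate, whereas the 4β-alkoxide would place the solvated metal under the angular methyl and the cis-fused isomers force the C1 silyloxy group axial. The step therefore needs methyl trans to O8 (secured by the C8 substituent) and 4α-O with 5α-H (secured by the chelate on the α face), and its weak point is that the chelate must outweigh the syn-axial C14/C15 methyl pair.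

Step 11
Reactants: 15 1β-(tert-butyldimethylsilyloxy)-4α-hydroxy-8α-(triethylsilyloxy)-11,12,13-trinor-5α-eudesman-6-one
Product: 16 1β-(tert-butyldimethylsilyloxy)-8α-(triethylsilyloxy)-4α-(trimethylsilyloxy)-11,12,13-trinor-5α-eudesman-6-one
Conditions: N-(trimethylsilyl)imidazole, CH2Cl2, rt
Reagents that add atoms: N-(trimethylsilyl)imidazole, C[Si](C)(C)n1ccnc1
Why: Silyl ether formation with a powerful neutral silylating agent should cap the hindered tertiary C4 alcohol without enolizing the ketone, which removes the retro-aldol opening of ring A from all later basic steps.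

Step 12
Reactants: 16 1β-(tert-butyldimethylsilyloxy)-8α-(triethylsilyloxy)-4α-(trimethylsilyloxy)-11,12,13-trinor-5α-eudesman-6-one; 17 methyl pyruvate
Product: 21 methyl 1β-(tert-butyldimethylsilyloxy)-11-hydroxy-6-oxo-8α-(triethylsilyloxy)-4α-(trimethylsilyloxy)-7αH-eudesman-12-oate (C11 epimers), via C7 lithium enolate 18 (not isolated), via 7α lithium aldolate 19 (not isolated), via dilithium enolate alkoxide 20 (not isolated)
Conditions: LiN(iPr)2 (1.1 equiv), THF, −78 °C; 17 (1.0 equiv), −78 °C; LiN(iPr)2 (1.5 equiv), −78 → −40 °C; AcOH, −78 °C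
Reagents that add atoms: none
Why: Aldol addition of the kinetic C7 lithium enolate (C5 is a blocked methine) to the ketone carbonyl of methyl pyruvate forms C7–C11 with the electrophile entering along the axial α trajectory, and re-deprotonation of the aldolate at C7 gives an enolate–alkoxide dianion (Fráter–Seebach type) that cannot undergo retro-aldol cleavage and should be protonated kinetically on the same axial α face, so that H7 ends up α and the side chain equatorial (7β), while C11 is a mixture that is erased later.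

Step 13
Reactants: 21 methyl 1β-(tert-butyldimethylsilyloxy)-11-hydroxy-6-oxo-8α-(triethylsilyloxy)-4α-(trimethylsilyloxy)-7αH-eudesman-12-oate
Product: 22 methyl 1β-(tert-butyldimethylsilyloxy)-6α,11-dihydroxy-8α-(triethylsilyloxy)-4α-(trimethylsilyloxy)eudesman-12-oate
Conditions: SmI2 (3 equiv), THF/MeOH (10:1), −78 → −20 °C; pH 7 buffer
Reagents that add atoms: none
Why: Single-electron (ketyl) reduction of the β-hydroxy ketone by SmI2 with methanol should give the thermodynamic equatorial 6α-alcohol, because the bulky oxygen–samarium group avoids the β-axial site that is syn-axial to the C14 and C15 methyls, whereas hydride reagents would attack from the open α face and give the 6β-alcohol; the acrylate double bond is not yet present and the hindered ester is not reduced.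

Step 14
Reactants: 22 methyl 1β-(tert-butyldimethylsilyloxy)-6α,11-dihydroxy-8α-(triethylsilyloxy)-4α-(trimethylsilyloxy)eudesman-12-oate
Product: 23 methyl 1β,6α-bis(tert-butyldimethylsilyloxy)-11-hydroxy-8α-(triethylsilyloxy)-4α-(trimethylsilyloxy)eudesman-12-oate
Conditions: TBSOTf (1.3 equiv), 2,6-lutidine, CH2Cl2, −78 → −20 °C
Reagents that add atoms: tert-butyldimethylsilyl triflate, CC(C)(C)[Si](C)(C)OS(=O)(=O)C(F)(F)F
Why: Silyl triflate silylation at low temperature should select the secondary C6 hydroxyl over the tertiary, inductively deactivated α-hydroxy ester at C11, and masking O6 prevents its lactonization onto C12 and its reaction in the dehydration.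

Step 15
Reactants: 23 methyl 1β,6α-bis(tert-butyldimethylsilyloxy)-11-hydroxy-8α-(triethylsilyloxy)-4α-(trimethylsilyloxy)eudesman-12-oate
Product: 24 methyl 1β,6α-bis(tert-butyldimethylsilyloxy)-8α-(triethylsilyloxy)-4α-(trimethylsilyloxy)eudesm-11(13)-en-12-oate
Conditions: Burgess reagent, toluene, 50 °C
Reagents that add atoms: none
Why: Burgess dehydration (syn elimination through the sulfamate ester) of the tertiary C11 alcohol should take a hydrogen from the C13 methyl rather than the single hindered H7, because a tetrasubstituted C7=C11 alkene would suffer allylic strain against both equatorial silyloxy groups at C6 and C8 and C7 is no longer acidified by a ketone.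

Step 16
Reactants: 24 methyl 1β,6α-bis(tert-butyldimethylsilyloxy)-8α-(triethylsilyloxy)-4α-(trimethylsilyloxy)eudesm-11(13)-en-12-oate
Product: 25 methyl 1β,6α-bis(tert-butyldimethylsilyloxy)-4α,8α-dihydroxyeudesm-11(13)-en-12-oate
Conditions: PPTS, MeOH/CH2Cl2, 0 °C → rt
Reagents that add atoms: none
Why: Mild acid-catalysed methanolysis of silyl ethers should remove the secondary triethylsilyl ether at O8 and the trimethylsilyl ether at O4, while the two hindered tert-butyldimethylsilyl ethers at O1 and O6 react far more slowly.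

Step 17
Reactants: 25 methyl 1β,6α-bis(tert-butyldimethylsilyloxy)-4α,8α-dihydroxyeudesm-11(13)-en-12-oate
Product: 26 methyl 8α-acetoxy-1β,6α-bis(tert-butyldimethylsilyloxy)-4α-hydroxyeudesm-11(13)-en-12-oate
Conditions: Ac2O, pyridine, DMAP (cat.), CH2Cl2, 0 °C
Reagents that add atoms: acetic anhydride, CC(=O)OC(C)=O
Why: Nucleophile-catalysed acylation should acetylate the only secondary hydroxyl (O8), the hindered tertiary C4 hydroxyl being inert under these conditions.

Step 18
Reactants: 26 methyl 8α-acetoxy-1β,6α-bis(tert-butyldimethylsilyloxy)-4α-hydroxyeudesm-11(13)-en-12-oate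
Product: 27 methyl 8α-acetoxy-1β,4α,6α-trihydroxyeudesm-11(13)-en-12-oate (CNP0272656.1)
Conditions: HF·pyridine, pyridine, THF, 0 °C → rt
Reagents that add atoms: none
Why: Fluoride-mediated desilylation under buffered, non-basic conditions should cleave both tert-butyldimethylsilyl ethers without acetyl migration or base-induced lactonization of the 6-hydroxy ester, giving the target with all seven stereocenters in place.

**Compound list**
1 | cis,cis-cyclohexane-1,3,5-triol | O[C@H]1C[C@@H](O)C[C@@H](O)C1 | starting material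
2 | (1R,3S,5s)-5-(triethylsilyloxy)cyclohexane-1,3-diol (meso) | O[C@H]1C[C@@H](O)C[C@@H](O[Si](CC)(CC)CC)C1 | intermediate
3 | (1R,3S,5S)-3-hydroxy-5-(triethylsilyloxy)cyclohexyl acetate | O[C@H]1C[C@@H](OC(C)=O)C[C@@H](O[Si](CC)(CC)CC)C1 | intermediate
4 | (1S,5R)-3-oxo-5-(triethylsilyloxy)cyclohexyl acetate | O=C1C[C@@H](OC(C)=O)C[C@@H](O[Si](CC)(CC)CC)C1 | intermediate
5 | (5R)-5-(triethylsilyloxy)cyclohex-2-en-1-one | O=C1C=CC[C@@H](O[Si](CC)(CC)CC)C1 | intermediate
6 | (5R)-1-ethenyl-5-(triethylsilyloxy)cyclohex-2-en-1-ol (both C1 epimers) | C=CC1(O)C=CC[C@@H](O[Si](CC)(CC)CC)C1 | intermediate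
7 | (5S)-3-ethenyl-5-(triethylsilyloxy)cyclohex-2-en-1-one | C=CC1=CC(=O)C[C@@H](O[Si](CC)(CC)CC)C1 | intermediate
8 | (5S)-3-oxo-5-(triethylsilyloxy)cyclohex-1-ene-1-carbaldehyde | O=CC1=CC(=O)C[C@@H](O[Si](CC)(CC)CC)C1 | intermediate
9 | but-3-enylmagnesium bromide | C=CCC[Mg]Br | starting material
10 | (5S)-3-[(1R)-1-hydroxypent-4-en-1-yl]-5-(triethylsilyloxy)cyclohex-2-en-1-one | C=CCC[C@@H](O)C1=CC(=O)C[C@@H](O[Si](CC)(CC)CC)C1 | intermediate
11 | (5S)-3-[(1R)-1-(tert-butyldimethylsilyloxy)pent-4-en-1-yl]-5-(triethylsilyloxy)cyclohex-2-en-1-one | C=CCC[C@@H](O[Si](C)(C)C(C)(C)C)C1=CC(=O)C[C@@H](O[Si](CC)(CC)CC)C1 | intermediate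
12 | (5S)-3-[(1R)-1-(tert-butyldimethylsilyloxy)-4-oxopentyl]-5-(triethylsilyloxy)cyclohex-2-en-1-one (key-step precursor) | CC(=O)CC[C@@H](O[Si](C)(C)C(C)(C)C)C1=CC(=O)C[C@@H](O[Si](CC)(CC)CC)C1 | intermediate
13 | lithium (3R,5S)-3-[(1R)-1-(tert-butyldimethylsilyloxy)-4-oxopentyl]-3-methyl-5-(triethylsilyloxy)cyclohex-1-en-1-olate (C5 enolate) | CC(=O)CC[C@@H](O[Si](C)(C)C(C)(C)C)[C@@]1(C)C=C(O[Li])C[C@@H](O[Si](CC)(CC)CC)C1 | intermediate
14 | lithium 4-alkoxide of the 5β (cis-fused) epimer of 15 | O=C1C[C@@H](O[Si](CC)(CC)CC)C[C@@]2(C)[C@H](O[Si](C)(C)C(C)(C)C)CC[C@@](C)(O[Li])[C@@H]12 | intermediate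
15 | 1β-(tert-butyldimethylsilyloxy)-4α-hydroxy-8α-(triethylsilyloxy)-11,12,13-trinor-5α-eudesman-6-one (key-step product) | O=C1C[C@@H](O[Si](CC)(CC)CC)C[C@@]2(C)[C@H](O[Si](C)(C)C(C)(C)C)CC[C@@](C)(O)[C@H]12 | intermediate
16 | 1β-(tert-butyldimethylsilyloxy)-8α-(triethylsilyloxy)-4α-(trimethylsilyloxy)-11,12,13-trinor-5α-eudesman-6-one | O=C1C[C@@H](O[Si](CC)(CC)CC)C[C@@]2(C)[C@H](O[Si](C)(C)C(C)(C)C)CC[C@@](C)(O[Si](C)(C)C)[C@H]12 | intermediate
17 | methyl pyruvate | CC(=O)C(=O)OC | starting material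
18 | C7 lithium enolate of 16 | [Li]OC1=C[C@@H](O[Si](CC)(CC)CC)C[C@@]2(C)[C@H](O[Si](C)(C)C(C)(C)C)CC[C@@](C)(O[Si](C)(C)C)[C@H]12 | intermediate
19 | lithium 11-alkoxide of the 7α (7βH) epimer of 21 | O=C1[C@@H](C(C)(O[Li])C(=O)OC)[C@@H](O[Si](CC)(CC)CC)C[C@@]2(C)[C@H](O[Si](C)(C)C(C)(C)C)CC[C@@](C)(O[Si](C)(C)C)[C@H]12 | intermediate
20 | dilithium C6-enolate 11-alkoxide of 21 | [Li]OC1=C(C(C)(O[Li])C(=O)OC)[C@@H](O[Si](CC)(CC)CC)C[C@@]2(C)[C@H](O[Si](C)(C)C(C)(C)C)CC[C@@](C)(O[Si](C)(C)C)[C@H]12 | intermediate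
21 | methyl 1β-(tert-butyldimethylsilyloxy)-11-hydroxy-6-oxo-8α-(triethylsilyloxy)-4α-(trimethylsilyloxy)-7αH-eudesman-12-oate (C11 epimers) | O=C1[C@H](C(C)(O)C(=O)OC)[C@@H](O[Si](CC)(CC)CC)C[C@@]2(C)[C@H](O[Si](C)(C)C(C)(C)C)CC[C@@](C)(O[Si](C)(C)C)[C@H]12 | intermediate
22 | methyl 1β-(tert-butyldimethylsilyloxy)-6α,11-dihydroxy-8α-(triethylsilyloxy)-4α-(trimethylsilyloxy)eudesman-12-oate | O[C@H]1[C@H](C(C)(O)C(=O)OC)[C@@H](O[Si](CC)(CC)CC)C[C@@]2(C)[C@H](O[Si](C)(C)C(C)(C)C)CC[C@@](C)(O[Si](C)(C)C)[C@H]12 | intermediate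
23 | methyl 1β,6α-bis(tert-butyldimethylsilyloxy)-11-hydroxy-8α-(triethylsilyloxy)-4α-(trimethylsilyloxy)eudesman-12-oate | CC(C)(C)[Si](C)(C)O[C@H]1[C@H](C(C)(O)C(=O)OC)[C@@H](O[Si](CC)(CC)CC)C[C@@]2(C)[C@H](O[Si](C)(C)C(C)(C)C)CC[C@@](C)(O[Si](C)(C)C)[C@H]12 | intermediate
24 | methyl 1β,6α-bis(tert-butyldimethylsilyloxy)-8α-(triethylsilyloxy)-4α-(trimethylsilyloxy)eudesm-11(13)-en-12-oate | CC(C)(C)[Si](C)(C)O[C@H]1[C@H](C(=C)C(=O)OC)[C@@H](O[Si](CC)(CC)CC)C[C@@]2(C)[C@H](O[Si](C)(C)C(C)(C)C)CC[C@@](C)(O[Si](C)(C)C)[C@H]12 | intermediate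
25 | methyl 1β,6α-bis(tert-butyldimethylsilyloxy)-4α,8α-dihydroxyeudesm-11(13)-en-12-oate | CC(C)(C)[Si](C)(C)O[C@H]1[C@H](C(=C)C(=O)OC)[C@@H](O)C[C@@]2(C)[C@H](O[Si](C)(C)C(C)(C)C)CC[C@@](C)(O)[C@H]12 | intermediate
26 | methyl 8α-acetoxy-1β,6α-bis(tert-butyldimethylsilyloxy)-4α-hydroxyeudesm-11(13)-en-12-oate | CC(C)(C)[Si](C)(C)O[C@H]1[C@H](C(=C)C(=O)OC)[C@@H](OC(C)=O)C[C@@]2(C)[C@H](O[Si](C)(C)C(C)(C)C)CC[C@@](C)(O)[C@H]12 | intermediate
27 | methyl 8α-acetoxy-1β,4α,6α-trihydroxyeudesm-11(13)-en-12-oate (CNP0272656.1) | C=C(C(=O)OC)[C@H]1[C@H](O)[C@@H]2[C@@](C)(C[C@@H]1OC(C)=O)[C@H](O)CC[C@@]2(C)O | target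

**Step count**
Total steps: 18. Longest linear sequence: 18 steps (1 → 27); 9 and 17 are purchased.

**Steps most likely to fail**

Step 10 (key step). Ring closure may stop at the kinetically accessible cis-fused stage, or C5 and C4 may settle wrongly because the syn-axial methyl pair offsets the chelate preference. Fallback: set out from 12, run the cuprate addition and closure cold (−78 → −40 °C) and quench cold to take the cis-fused ketol 1β-(tert-butyldimethylsilyloxy)-4α-hydroxy-8α-(triethylsilyloxy)-11,12,13-trinor-5β-eudesman-6-one F1. Silylate O4 with N-(trimethylsilyl)imidazole to its 4α-trimethylsilyl ether F2. Then equilibrate the ring-fusion carbon with DBU in toluene at 60 °C: with O4 blocked no retro-aldol is possible, so only C5 epimerizes, away from the isomer whose C1 silyloxy group is axial (a known base epimerization of a 1-decalone ring fusion). The route is rejoined at 16.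

Step 12. The strained axial aldolate may revert (loss of pyruvate) on warming, the second deprotonation may be incomplete, or protonation may show poor facial selectivity and leave the 7α epimer. Fallback: set out from 16 and carry C11–C13 as an isopropenyl group, which is inert to SmI2.
- LiN(iPr)2 then acetone gives the aldol adduct 1β-(tert-butyldimethylsilyloxy)-11-hydroxy-8α-(triethylsilyloxy)-4α-(trimethylsilyloxy)eudesman-6-one F3.
- MsCl/Et3N then DBU gives the conjugated 1β-(tert-butyldimethylsilyloxy)-8α-(triethylsilyloxy)-4α-(trimethylsilyloxy)eudesm-7(11)-en-6-one F4.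
- LiN(iPr)2 at −78 °C then AcOH (deconjugative kinetic α-protonation of the dienolate on the axial α face) sets C7 and gives 1β-(tert-butyldimethylsilyloxy)-8α-(triethylsilyloxy)-4α-(trimethylsilyloxy)-7αH-eudesm-11(13)-en-6-one F5.
- SmI2/MeOH gives 1β-(tert-butyldimethylsilyloxy)-8α-(triethylsilyloxy)-4α-(trimethylsilyloxy)eudesm-11(13)-en-6α-ol F6.
- TBSOTf/2,6-lutidine gives 1β,6α-bis(tert-butyldimethylsilyloxy)-8α-(triethylsilyloxy)-4α-(trimethylsilyloxy)eudesm-11(13)-ene F7.
- SeO2/t-BuOOH, completed with MnO2, oxidizes the C12 methyl to 1β,6α-bis(tert-butyldimethylsilyloxy)-8α-(triethylsilyloxy)-4α-(trimethylsilyloxy)eudesm-11(13)-en-12-al F8.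
- NaClO2 (Pinnick oxidation) gives 1β,6α-bis(tert-butyldimethylsilyloxy)-8α-(triethylsilyloxy)-4α-(trimethylsilyloxy)eudesm-11(13)-en-12-oic acid F9.
- Trimethylsilyldiazomethane in MeOH gives the methyl ester, and the route is rejoined at 24.

Step 13. The 6-alkoxide formed in the reduction may close onto the C12 ester (lactonization with loss of methanol), or facial control may be incomplete. Fallback: set out from 22 as obtained, or from its lactone, and drive the mixture fully to the lactone 1β-(tert-butyldimethylsilyloxy)-11-hydroxy-8α-(triethylsilyloxy)-4α-(trimethylsilyloxy)eudesman-12,6α-olide F10. Open it with LiOH in THF/H2O at 0 °C to lithium 1β-(tert-butyldimethylsilyloxy)-6α,11-dihydroxy-8α-(triethylsilyloxy)-4α-(trimethylsilyloxy)eudesman-12-oate F11. Alkylate the carboxylate with MeI in DMF without acidification (the known way to hold a γ-hydroxy methyl ester open). The route is rejoined at 22.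

Further compounds
F1 | step 10 | 1β-(tert-butyldimethylsilyloxy)-4α-hydroxy-8α-(triethylsilyloxy)-11,12,13-trinor-5β-eudesman-6-one | O=C1C[C@@H](O[Si](CC)(CC)CC)C[C@@]2(C)[C@H](O[Si](C)(C)C(C)(C)C)CC[C@@](C)(O)[C@@H]12
F2 | step 10 | 1β-(tert-butyldimethylsilyloxy)-8α-(triethylsilyloxy)-4α-(trimethylsilyloxy)-11,12,13-trinor-5β-eudesman-6-one | O=C1C[C@@H](O[Si](CC)(CC)CC)C[C@@]2(C)[C@H](O[Si](C)(C)C(C)(C)C)CC[C@@](C)(O[Si](C)(C)C)[C@@H]12
F3 | step 12 | 1β-(tert-butyldimethylsilyloxy)-11-hydroxy-8α-(triethylsilyloxy)-4α-(trimethylsilyloxy)eudesman-6-one (C7 as formed) | O=C1C(C(C)(C)O)[C@@H](O[Si](CC)(CC)CC)C[C@@]2(C)[C@H](O[Si](C)(C)C(C)(C)C)CC[C@@](C)(O[Si](C)(C)C)[C@H]12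
F4 | step 12 | 1β-(tert-butyldimethylsilyloxy)-8α-(triethylsilyloxy)-4α-(trimethylsilyloxy)eudesm-7(11)-en-6-one | O=C1C(=C(C)C)[C@@H](O[Si](CC)(CC)CC)C[C@@]2(C)[C@H](O[Si](C)(C)C(C)(C)C)CC[C@@](C)(O[Si](C)(C)C)[C@H]12
F5 | step 12 | 1β-(tert-butyldimethylsilyloxy)-8α-(triethylsilyloxy)-4α-(trimethylsilyloxy)-7αH-eudesm-11(13)-en-6-one | O=C1[C@H](C(C)=C)[C@@H](O[Si](CC)(CC)CC)C[C@@]2(C)[C@H](O[Si](C)(C)C(C)(C)C)CC[C@@](C)(O[Si](C)(C)C)[C@H]12
F6 | step 12 | 1β-(tert-butyldimethylsilyloxy)-8α-(triethylsilyloxy)-4α-(trimethylsilyloxy)eudesm-11(13)-en-6α-ol | O[C@H]1[C@H](C(C)=C)[C@@H](O[Si](CC)(CC)CC)C[C@@]2(C)[C@H](O[Si](C)(C)C(C)(C)C)CC[C@@](C)(O[Si](C)(C)C)[C@H]12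
F7 | step 12 | 1β,6α-bis(tert-butyldimethylsilyloxy)-8α-(triethylsilyloxy)-4α-(trimethylsilyloxy)eudesm-11(13)-ene | CC(C)(C)[Si](C)(C)O[C@H]1[C@H](C(C)=C)[C@@H](O[Si](CC)(CC)CC)C[C@@]2(C)[C@H](O[Si](C)(C)C(C)(C)C)CC[C@@](C)(O[Si](C)(C)C)[C@H]12
F8 | step 12 | 1β,6α-bis(tert-butyldimethylsilyloxy)-8α-(triethylsilyloxy)-4α-(trimethylsilyloxy)eudesm-11(13)-en-12-al | CC(C)(C)[Si](C)(C)O[C@H]1[C@H](C(=C)C=O)[C@@H](O[Si](CC)(CC)CC)C[C@@]2(C)[C@H](O[Si](C)(C)C(C)(C)C)CC[C@@](C)(O[Si](C)(C)C)[C@H]12
F9 | step 12 | 1β,6α-bis(tert-butyldimethylsilyloxy)-8α-(triethylsilyloxy)-4α-(trimethylsilyloxy)eudesm-11(13)-en-12-oic acid | CC(C)(C)[Si](C)(C)O[C@H]1[C@H](C(=C)C(=O)O)[C@@H](O[Si](CC)(CC)CC)C[C@@]2(C)[C@H](O[Si](C)(C)C(C)(C)C)CC[C@@](C)(O[Si](C)(C)C)[C@H]12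
F10 | step 13 | 1β-(tert-butyldimethylsilyloxy)-11-hydroxy-8α-(triethylsilyloxy)-4α-(trimethylsilyloxy)eudesman-12,6α-olide | CC1(O)C(=O)O[C@H]2[C@H]1[C@@H](O[Si](CC)(CC)CC)C[C@@]3(C)[C@H](O[Si](C)(C)C(C)(C)C)CC[C@@](C)(O[Si](C)(C)C)[C@H]23
F11 | step 13 | lithium 1β-(tert-butyldimethylsilyloxy)-6α,11-dihydroxy-8α-(triethylsilyloxy)-4α-(trimethylsilyloxy)eudesman-12-oate | [Li+].O[C@H]1[C@H](C(C)(O)C(=O)[O-])[C@@H](O[Si](CC)(CC)CC)C[C@@]2(C)[C@H](O[Si](C)(C)C(C)(C)C)CC[C@@](C)(O[Si](C)(C)C)[C@H]12
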